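Decide first to follow one molecule of D and leave the early curve aside.

all flasks: J 200 mM (held)

| run | D | remark | time |
|---|---|---|---|
| noon | 0.30 M | run made earlier |  |
| spring | 2.3 M | run made earlier |  |
| south-west | 0.40 M |  | 8.0 min |
| south-east | 1.5 M |  | 8.0 min |
| north | 3.0 M |  | 8.0 min |
| north-east | 0.50 M |  | 8.0 min |
| north-west | 0.80 M |  | 8.0 min |
- noon (time / min: L / %, D / %): 0.833: 28.3, 0; 1.50: 37.7, 0; 2.50: 42.0, 0; 3.00: 42.5, 0; 4.00: 41.0, 0; 5.00: 43.0, 1.0; 6.00: 42.2, 0
- spring (time / min: L / %, D / %): 0.833: 9.5, 1.0; 1.50: 10.8, 1.6; 2.50: 13.3, 0; 3.00: 14.1, 0.9; 4.00: 14.2, 0; 5.00: 13.0, 0.1; 6.00: 15.8, 0.7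

(scatter of a reading: 1 percentage point)
- all flasks from highest to lowest amount of L, in percent of the D charged, at 8.0 min (south-west / south-east / north / north-east / north-west)
- the amount of L, in percent of the D charged of the flask you put first, at 8.0 min
- the amount of L, in percent of the D charged of the flask you put last, at 8.0 min
- given per volume of solution although it is solid: D
- at the start none of D is in solution
- at the start none of J is in solution
- what has only dissolved of D counts as not reacted

Is a flask still moving at the asked time? Take the mean of the last 5 readings. In the noon run L stands near 42.1% from 2.50 min on. In the spring run it stands near 14.1%, and D reads near zero in both. The asked 8.0 min is 3.20 times that first plateau reading, so you read each new flask as a plateau.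

Then what are the molecule's chances? A plateau yield is its chance of ending in L, the selectivity at the fork. With J held the same, that chance reads lower in the spring run, at the larger charge, so the other way gains more from crowding than the way to L does.

How steeply does the chance fall? Define the fall exponent as the logarithm of the ratio of two plateau yields over the logarithm of the inverse ratio of their charges: 0.538. South-west has the smallest charge and north the largest, so you rank the flasks by charge. From the noon run you reckon 36.1% for south-west, and from the spring run 12.2% for north.

The forecast, from “yield ∝ D^-0.5”, says south-west > north-east > north-west > south-east > north, with 37% and 12.6%.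

The flasks give south-west > north-east > north-west > south-east > north, with 36.5% and 12.2%.

    X ⇌ G (K = 6.80, k = 0.00210 /s)
    2 Q → E (k = 0.0830 /M/s)
    D ⇌ Q, rate k3*(cs3 - [Q]) while solid is left; crystals form when [Q] > cs3 (solubility = 1.20 M, k = 0.260 /s)
    J ⇌ X, rate k4*(csat - [X]) (kL = 0.0810 /s)
    Q + X → L (k = 0.130 /M/s)

Here Q is dissolved D, X is dissolved J, and E comes from two Q and counts as two in every percentage. In south-west the dissolving of D has done half of its turnover up to 8.0 min by 0.701 s, and the transfer of J to X has done the same share of its own by 0.639 min. At 8.00 min south-west holds L 36.5% and E 63.5%. For the neighbour of south-west with 0.24 M of D, the fall exponent of 0.538 reckoned from the noon run gives 47.5%, and that flask gives 48.1%.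

The readings are simulated with constants of no real substance, and the scatter is random.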